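Ring B, the acetylated cyclohexadienone (C1 ring ketone, C2 acetyl-bearing, C3 and C5 enol carbons, C4 quaternary, C6 bridge-bearing), is a dearomatised tetraketide and is built the way a polyketide synthase extends and folds a chain. The precursor is a pyran-2,4-dione, a C-methylated, C-geranylated triacetic acid lactone that masks the triketide and already carries C4 as a single enantiomer (asymmetric allylation). In one flask a thioacetate enolate opens its lactone carbonyl (bond C5–C6) and the released diketonate closes onto the thioester (bond C1–C2). The step exploits the alternating 1,3,5-oxygenation of ring B and its hydrogen-free C4. Ring A is joined last through the methylene bridge.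

Key step: step 2

Assumption: the (S,S)-DACH-phenyl Trost ligand is taken to give the S-configured dione in step 1; if the sense of induction is the opposite, its (R,R)-enantiomer is used. Geranyl stands for (2E)-3,7-dimethylocta-2,6-dien-1-yl, and triketone rings are written in the enol tautomer of the target.

Step 1
Reactants: 1 4-hydroxy-3,6-dimethyl-2H-pyran-2-one; 2 geranyl acetate
Product: 3 (3S)-3-geranyl-3,6-dimethyl-2H-pyran-2,4(3H)-dione
Conditions: Pd2(dba)3·CHCl3 (2.5 mol %), (S,S)-DACH-phenyl Trost ligand (7.5 mol %), Et3N (1.2 equiv), CH2Cl2, 0 °C → rt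
Reagents that add atoms: none
Why: Tsuji–Trost asymmetric allylic alkylation, in which zerovalent palladium ionises 2 to the syn-π-geranyl complex, the soft pyronate of 1 attacks its unsubstituted terminus through C3 (O-allylation is reversible under the catalyst), and the chiral pocket of the ligand selects the enolate face, which should set C3 as S.

Step 2
Reactants: 3 (3S)-3-geranyl-3,6-dimethyl-2H-pyran-2,4(3H)-dione; 4 S-tert-butyl thioacetate
Product: 7 (4R)-2-acetyl-4-geranyl-3,5-dihydroxy-4-methylcyclohexa-2,5-dien-1-one, via lithium thioester enolate 5 (not isolated), via open-chain triketo thioester 6 (not isolated)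
Conditions: 4 (2.5 equiv), LiN(SiMe3)2 (2.5 equiv), THF, −78 °C; then 3, −78 → −30 °C; then AcOH (2.5 equiv), MgBr2·OEt2 (1.1 equiv), Et3N (1.1 equiv), 40 °C; aq. HCl work-up
Reagents that add atoms: none
Why: Claisen condensation: enolate 5 adds to the lactone carbonyl of 3 (pyranone C-2, the future C5 of ring B), a vinylogous anhydride carbonyl, and collapse expels the β-diketonate, which opens the ring to the dianion of 6 and forms bond C5–C6. After neutralisation and re-enolisation as the magnesium mono-enolate, the diketonate carbon attacks the thioester in a 6-(enolendo)-exo-trig Claisen (Dieckmann-type) cyclisation that expels tert-butylthiolate and forms bond C1–C2, the closure a polyketide synthase uses for acylphloroglucinols. The closest known reaction types are the Fujimoto–Belleau opening of enol lactones by carbanions with recyclisation to a carbocycle, and the base-mediated Claisen cyclisation of 3,5,7-triketo esters to acylphloroglucinols. No stereocentre is formed: C4 has no hydrogen and lies outside both enolates, so the configuration from step 1 is retained (S in 3 and R in 7 are the same spatial arrangement, only the priorities change). The step needs attack at the lactone carbonyl instead of at the ketone or at C-6 of the pyranone, which the anhydride-like activation of that carbonyl and the low temperature favour. It also needs C- over O-acylation in the closure, which magnesium chelation of the diketonate oxygens should secure, while the competing aldol adduct cannot aromatise at quaternary C4 and reverts, so the stabilised trione enolate is the sink.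

Step 3
Reactants: 8 phloroglucinol; 9 butanoyl chloride
Product: 10 1-(2,4,6-trihydroxyphenyl)butan-1-one
Conditions: AlCl3 (4 equiv), PhNO2/CH2Cl2, 0 → 50 °C; aq. HCl
Reagents that add atoms: none
Why: Friedel–Crafts acylation of the symmetrical, electron-rich ring, which should stop after one acylation because the chelated aryl ketone is deactivated.

Step 4
Reactants: 10 1-(2,4,6-trihydroxyphenyl)butan-1-one; 11 geranyl bromide
Product: 12 1-(3-geranyl-2,4,6-trihydroxyphenyl)butan-1-one
Conditions: 10 (2 equiv), 11 (1 equiv), 10% aq. KOH, 0 °C → rt
Reagents that add atoms: none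
Why: C-alkylation of the ambident phenolate by allylic SN2 substitution, favoured in water where the phenolate oxygens are hydrogen-bonded; the two free ring positions of 10 are equivalent, the excess of 10 limits double alkylation, and the E-alkene is not touched.

Step 5
Reactants: 12 1-(3-geranyl-2,4,6-trihydroxyphenyl)butan-1-one
Product: 13 1-{3-[(dimethylamino)methyl]-5-geranyl-2,4,6-trihydroxyphenyl}butan-1-one
Conditions: CH2O (37% aq., 1.5 equiv), Me2NH (40% aq., 1.5 equiv), EtOH, 0 °C
Reagents that add atoms: formaldehyde C=O; dimethylamine CNC
Why: Mannich aminomethylation at the single free, strongly nucleophilic ring carbon of the phloroglucinol, with an excess of the iminium partner so that unreacted 12 does not capture the product.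

Step 6
Reactants: 13 1-{3-[(dimethylamino)methyl]-5-geranyl-2,4,6-trihydroxyphenyl}butan-1-one; 7 (4R)-2-acetyl-4-geranyl-3,5-dihydroxy-4-methylcyclohexa-2,5-dien-1-one
Product: 15 (4R)-2-acetyl-6-[(3-butanoyl-5-geranyl-2,4,6-trihydroxyphenyl)methyl]-4-geranyl-3,5-dihydroxy-4-methylcyclohexa-2,5-dien-1-one, via o-quinone methide 14 (not isolated)
Conditions: 7 (1.1 equiv), 1,4-dioxane, 60 °C; pH 4 buffer wash
Reagents that add atoms: none
Why: Elimination of dimethylamine from the phenolic Mannich base (protonated by the vinylogous acid 7) gives o-quinone methide 14, which is captured in a Michael addition by C6 of 7, its only free nucleophilic ring carbon, with re-aromatisation of ring A as driving force and the remote C4 stereocentre untouched.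

Compound list
1 | 4-hydroxy-3,6-dimethyl-2H-pyran-2-one | CC1=CC(O)=C(C)C(=O)O1 | starting material
2 | geranyl acetate, (2E)-3,7-dimethylocta-2,6-dien-1-yl acetate | CC(=O)OC/C=C(\C)CCC=C(C)C | starting material
3 | (3S)-3-geranyl-3,6-dimethyl-2H-pyran-2,4(3H)-dione | CC1=CC(=O)[C@](C)(C/C=C(\C)CCC=C(C)C)C(=O)O1 | intermediate
4 | S-tert-butyl thioacetate | CC(=O)SC(C)(C)C | starting material
5 | lithium enolate of S-tert-butyl thioacetate, lithium 1-(tert-butylsulfanyl)ethen-1-olate (formed in the flask) | [Li]OC(=C)SC(C)(C)C | intermediate
6 | S-tert-butyl (4S)-4-geranyl-4-methyl-3,5,7-trioxooctanethioate (formed in the flask, present as its enolates) | CC(=O)CC(=O)[C@](C)(C/C=C(\C)CCC=C(C)C)C(=O)CC(=O)SC(C)(C)C | intermediate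
7 | (4R)-2-acetyl-4-geranyl-3,5-dihydroxy-4-methylcyclohexa-2,5-dien-1-one | CC(=O)C1=C(O)[C@](C)(C/C=C(\C)CCC=C(C)C)C(O)=CC1=O | intermediate
8 | phloroglucinol, benzene-1,3,5-triol | Oc1cc(O)cc(O)c1 | starting material
9 | butanoyl chloride | CCCC(Cl)=O | starting material
10 | 1-(2,4,6-trihydroxyphenyl)butan-1-one | CCCC(=O)c1c(O)cc(O)cc1O | intermediate
11 | geranyl bromide, (2E)-1-bromo-3,7-dimethylocta-2,6-diene | BrC/C=C(\C)CCC=C(C)C | starting material
12 | 1-(3-geranyl-2,4,6-trihydroxyphenyl)butan-1-one | CCCC(=O)c1c(O)cc(O)c(C/C=C(\C)CCC=C(C)C)c1O | intermediate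
13 | 1-{3-[(dimethylamino)methyl]-5-geranyl-2,4,6-trihydroxyphenyl}butan-1-one | CCCC(=O)c1c(O)c(CN(C)C)c(O)c(C/C=C(\C)CCC=C(C)C)c1O | intermediate
14 | 2-butanoyl-4-geranyl-3,5-dihydroxy-6-methylidenecyclohexa-2,4-dien-1-one, o-quinone methide (formed in the flask) | CCCC(=O)C1=C(O)C(C/C=C(\C)CCC=C(C)C)=C(O)C(=C)C1=O | intermediate
15 | (4R)-2-acetyl-6-[(3-butanoyl-5-geranyl-2,4,6-trihydroxyphenyl)methyl]-4-geranyl-3,5-dihydroxy-4-methylcyclohexa-2,5-dien-1-one | CCCC(=O)c1c(O)c(C/C=C(\C)CCC=C(C)C)c(O)c(CC2=C(O)[C@@](C)(C/C=C(\C)CCC=C(C)C)C(O)=C(C(C)=O)C2=O)c1O | target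

Total step count: 6. Longest linear sequence: 4 steps (steps 3, 4, 5 and 6); the ring B branch (steps 1, 2 and 6) is 3 steps.

Steps most likely to fail

1. Step 2. The enolate may add to the ketone or to C-6 of the pyranone instead of the lactone carbonyl, or abstract a proton from the C-6 methyl group. The chain may also close through the diketonate oxygen to a pyranone instead of through carbon. The fallback separates the two bond formations and reverses their order, using soft-enolisation C-acylation and a Dieckmann condensation. It sets out from 3, whose lactone is opened with methanol (MeOH, Et3N, DMAP cat., rt) to methyl (2S)-2-geranyl-2-methyl-3,5-dioxohexanoate F1. The magnesium diketonate of F1 is C-acetylated (MgCl2, pyridine, acetyl chloride, CH2Cl2, 0 °C) to methyl (2S)-4-acetyl-2-geranyl-2-methyl-3,5-dioxohexanoate F2. LiN(SiMe3)2 (3 equiv, THF, −78 → 0 °C) should then close one of the two equivalent acetyl groups of F2 onto the ester, and the route is rejoined at 7.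

2. Step 1. Facial selectivity may be poor because the pyronate is nearly symmetric about C3 (ring oxygen on one side, C5–H on the other) and the ligand has to tell these apart. Partial loss of the E-geometry through π–σ–π isomerisation of the allyl complex is a lesser risk. The fallback gives up asymmetric catalysis for a racemic synthesis with resolution. It sets out from 1 and 2, which with an achiral catalyst (Pd(PPh3)4, Et3N, THF, rt) should give racemic 3-geranyl-3,6-dimethyl-2H-pyran-2,4(3H)-dione F3. Preparative chromatography on a chiral stationary phase (amylose tris(3,5-dimethylphenylcarbamate), supercritical CO2/MeOH) separates the enantiomers, and the S-enantiomer is 3, where the route is rejoined.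

3. Step 6. The methylene bridge may exchange by retro-Michael cleavage and re-addition, which would scramble the partners into the two symmetrical dimers. A geranyl chain may also cyclise onto a neighbouring hydroxyl group under the acidic, warm conditions. The fallback reverses the roles of the two rings so that the coupling can run at room temperature. It sets out from 7, which is aminomethylated (CH2O, Me2NH, EtOH, 0 °C) to (4R)-2-acetyl-6-[(dimethylamino)methyl]-4-geranyl-3,5-dihydroxy-4-methylcyclohexa-2,5-dien-1-one F4. This zwitterionic Mannich base should lose dimethylamine at rt (CH2Cl2) and alkylate the free ring carbon of 12 by elimination–addition, which comes back to the route at 15.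

Further compounds
F1 | step 2 | methyl (2S)-2-geranyl-2-methyl-3,5-dioxohexanoate | COC(=O)[C@@](C)(C/C=C(\C)CCC=C(C)C)C(=O)CC(C)=O
F2 | step 2 | methyl (2S)-4-acetyl-2-geranyl-2-methyl-3,5-dioxohexanoate | COC(=O)[C@@](C)(C/C=C(\C)CCC=C(C)C)C(=O)C(C(C)=O)C(C)=O
F3 | step 1 | racemic 3-geranyl-3,6-dimethyl-2H-pyran-2,4(3H)-dione | CC1=CC(=O)C(C)(C/C=C(\C)CCC=C(C)C)C(=O)O1
F4 | step 6 | (4R)-2-acetyl-6-[(dimethylamino)methyl]-4-geranyl-3,5-dihydroxy-4-methylcyclohexa-2,5-dien-1-one | CN(C)CC1=C(O)[C@@](C)(C/C=C(\C)CCC=C(C)C)C(O)=C(C(C)=O)C1=O
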